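**Plan**

- Retrosynthetic cuts, in order: the three acetates and the C16 ether; the C17–CH3 bond; the lactone O–C7 bond, which is reconnected as a temporary C7–C19 bond (cyclobutanone); then C17–C19 and C7–C8 together ([2+2] of a C7=C19 ketene with a C8=C17 enol ether); the enol ether back to a lactone C8=O; C3=C4 (metathesis); C9–C10 (aldol); the ester O–C8.
- Forward ring order: cyclohexene (Diels–Alder) → nine-membered lactone (aldol union of two fragments, then metathesis) → its exocyclic enol ether → tetrahydrofuran, cyclobutanone and ten-membered carbocycle in one event → γ-lactone by ring expansion of the cyclobutanone.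
- Enabling feature: the C5–O–C8 ether oxygen of the tetrahydrofuran ring. C7 and C8 are separated only by C6, C5 and O, so a ketene at C7 on the C5 arm of the nine-membered ether reaches the C8=C17 enol ether through a five-membered ring, and the C7–C8 bond that closes this ring also closes the C1–C10 carbocycle.
- Stereochemistry: C6 from D-serine; C5 by Cornforth-controlled vinyl addition; C1 and C14 by a catalytic enantioselective Diels–Alder reaction; C2 by chelation-controlled addition; C9 and C10 by a syn-selective titanium aldol reaction; C7 and C8 dictated by C5 and the cis fusion of the bicyclo[3.2.0] unit; C17 by enolate alkylation anti to the C9 branch.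

Key step: step 20

Remark: briarane numbering is used throughout (C1 quaternary carbon with CH3 = C15; C2–C10 ten-membered ring with C3=C4, C5 bearing C16, C6–Cl, C7–O(lactone), C8 ether carbon; C11–C14 six-membered ring with C11=C20; C17(CH3 = C18)–C19(=O) lactone).
Remark: the hand of the oxazaborolidinium catalyst in step 8 is assigned from the formyl C–H···O binding model; should the first adduct show the opposite hand, the antipodal catalyst is used.

**Fragment 1 (C3–C8, C16, C19)**

Step 1
Reactants: 1 D-serine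
Product: 2 (R)-2-chloro-3-hydroxypropanoic acid
Conditions: NaNO2, 6 M HCl, H2O, 0 °C → rt
Reagents that add atoms: hydrogen chloride, Cl
Why: Diazotisation of the α-amino acid; the carboxylate displaces N2 to an α-lactone that chloride reopens, so the C–Cl bond forms with net retention and the α-carbon of D-serine becomes C6.

Step 2
Reactants: 2 (R)-2-chloro-3-hydroxypropanoic acid
Product: 4 (R)-2-chloro-3-(triethylsilyloxy)propanoic acid, via bis-silyl ester 3 (not isolated)
Conditions: Et3SiCl (2.2 equiv), imidazole, CH2Cl2, 0 °C; then H2O/THF, pH 5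
Reagents that add atoms: chlorotriethylsilane, CC[Si](Cl)(CC)CC
Why: O-Silylation of alcohol and acid followed by selective hydrolysis of the silyl ester, which is far more labile than the primary alkyl silyl ether.

Step 3
Reactants: 4 (R)-2-chloro-3-(triethylsilyloxy)propanoic acid
Product: 6 (R)-3-chloro-1-diazo-4-(triethylsilyloxy)butan-2-one, via mixed anhydride 5 (not isolated)
Conditions: i-BuOCOCl, N-methylmorpholine, THF, −20 °C; then CH2N2, Et2O, 0 °C
Reagents that add atoms: diazomethane, C=[N+]=[N-]
Why: Acylation of diazomethane by a mixed carbonic anhydride (first half of the Arndt–Eistert protocol) at low temperature, which should leave the α-chloro stereocentre untouched.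

Step 4
Reactants: 6 (R)-3-chloro-1-diazo-4-(triethylsilyloxy)butan-2-one
Product: 7 (R)-3-chloro-1-(4-methoxybenzyloxy)-4-(triethylsilyloxy)butan-2-one
Conditions: Rh2(OAc)4 (1 mol %), 4-methoxybenzyl alcohol, CH2Cl2, rt
Reagents that add atoms: 4-methoxybenzyl alcohol, COc1ccc(CO)cc1
Why: Rh2(OAc)4-catalysed O–H insertion of the α-diazo ketone carbenoid into the alcohol, which installs C16 already carrying its ether protecting group.

Step 5
Reactants: 7 (R)-3-chloro-1-(4-methoxybenzyloxy)-4-(triethylsilyloxy)butan-2-one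
Product: 8 (3R,4R)-4-chloro-3-[(4-methoxybenzyloxy)methyl]-5-(triethylsilyloxy)pent-1-en-3-ol
Conditions: CH2=CHMgBr, THF, −78 °C; NH4Cl quench at −78 °C
Reagents that add atoms: vinylmagnesium bromide, C=C[Mg]Br
Why: Grignard addition to an α-chloro ketone under Cornforth (polar Felkin–Anh) control, the vinyl group entering anti to the C–Cl bond, which sets the C5 carbinol relative to C6; the cold quench should prevent closure of the chlorohydrin to an epoxide.

Step 6
Reactants: 8 tertiary alcohol
Product: 9 (3R,4R)-4-chloro-3-[(4-methoxybenzyloxy)methyl]-5-(triethylsilyloxy)pent-1-en-3-yl bromoacetate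
Conditions: BrCH2COBr, pyridine, DMAP (cat.), CH2Cl2, 0 °C
Reagents that add atoms: bromoacetyl bromide, BrCC(Br)=O
Why: Acylation of the hindered tertiary alcohol by a small, very reactive acyl bromide under weakly basic conditions that do not deprotonate the chlorohydrin.

Step 7
Reactants: 9 bromoacetate
Product: 11 glyoxylate ester of 8 (2-oxoacetate), via nitrate ester 10 (not isolated)
Conditions: AgNO3, MeCN, rt; then NaOAc, DMSO, rt
Reagents that add atoms: silver nitrate, [Ag+].[O-][N+](=O)[O-]
Why: Kornblum-type oxidation: bromide/nitrate exchange driven by precipitation of AgBr, then base-induced loss of nitrite from the α-nitrooxy ester gives the aldehyde.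

**Fragment 2 (C1, C2, C10–C15)**

Step 8
Reactants: 12 methacrolein; 13 (E)-1-(trimethylsilyloxy)buta-1,3-diene
Product: 15 (1R,2S)-2-hydroxy-1-methylcyclohex-3-ene-1-carbaldehyde, via silyl ether adduct 14 (not isolated)
Conditions: (R)-diphenylprolinol-derived B-o-tolyl oxazaborolidine (10 mol %), Tf2NH (10 mol %), CH2Cl2, −78 °C; then citric acid, THF/H2O, 0 °C
Reagents that add atoms: none
Why: Catalytic enantioselective Diels–Alder reaction of an α-substituted acrolein with a 1-oxygenated diene; ortho regiochemistry and formyl-endo addition should place CHO (C2) cis to the C14 oxygen, and the catalyst directs the diene to the Cα-si face, which sets C1 and C14.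

Step 9
Reactants: 15 hydroxy aldehyde
Product: 16 (S)-1-[(1S,2S)-2-hydroxy-1-methylcyclohex-3-en-1-yl]prop-2-en-1-ol
Conditions: CH2=CHMgBr (3 equiv), THF, −78 °C
Reagents that add atoms: vinylmagnesium bromide, C=C[Mg]Br
Why: Chelation-controlled Grignard addition: the magnesium alkoxide of the β-hydroxy aldehyde forms a six-membered chelate cis-fused to the cyclohexene, and vinyl should attack its convex face (the side of the C15 methyl group), giving the anti-1,3-diol with the required C2 configuration.

Step 10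
Reactants: 16 diol
Product: 17 bis(tert-butyldimethylsilyl) ether of 16
Conditions: TBSOTf, 2,6-lutidine, CH2Cl2, 0 °C
Reagents that add atoms: tert-butyldimethylsilyl triflate, CC(C)(C)[Si](C)(C)OS(=O)(=O)C(F)(F)F
Why: Standard silylation of two hindered secondary alcohols with a silyl triflate.

Step 11
Reactants: 17 bis-silyl ether
Product: 18 (4S,5S)-4-(tert-butyldimethylsilyloxy)-5-[(1S)-1-(tert-butyldimethylsilyloxy)prop-2-en-1-yl]-5-methylcyclohex-2-en-1-one
Conditions: Rh2(cap)4 (dirhodium tetrakis(caprolactamate), 1 mol %), t-BuOOH, K2CO3, CH2Cl2, rt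
Reagents that add atoms: tert-butyl hydroperoxide, CC(C)(C)OO
Why: Dirhodium-catalysed allylic oxidation with t-BuOOH; hydrogen abstraction should occur at C11, the only unhindered allylic CH2, and the allyl radical should be trapped at that same, less encumbered terminus to give the enone with the C11 carbonyl.

**Union and endgame**

Step 12
Reactants: 18 enone; 11 glyoxylate ester
Product: 21 syn-aldol adduct (C9–C10 bond; ester of 8 at C8; free 9-OH; C9 branch trans to the C2 side chain), via lithium dienolate 19 (not isolated), via titanium dienolate 20 (not isolated)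
Conditions: LiN(i-Pr)2, THF, −78 °C; ClTi(Oi-Pr)3, −78 → −40 °C; then 11, −78 °C
Reagents that add atoms: none
Why: Kinetic α′-deprotonation of the enone (C10 is its only α′ position), transmetallation to the triisopropoxytitanium enolate and aldol addition through a closed Zimmerman–Traxler-type transition state, which with titanium enolates of cyclic ketones favours the syn adduct (C9), the aldehyde approaching C10 anti to the bulky C2 side chain on C1.

Step 13
Reactants: 21 aldol adduct
Product: 22 9-O-tert-butyldimethylsilyl ether of 21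
Conditions: TBSOTf, 2,6-lutidine, CH2Cl2, −40 → 0 °C
Reagents that add atoms: tert-butyldimethylsilyl triflate, CC(C)(C)[Si](C)(C)OS(=O)(=O)C(F)(F)F
Why: Silylation of the β-hydroxy ketone under non-basic conditions, which blocks retro-aldol cleavage and dehydration.

Step 14
Reactants: 22 enone
Product: 23 saturated C11 ketone (C12–C13 dihydro-22)
Conditions: [(Ph3P)CuH]6, H2O (2 equiv), benzene, rt
Reagents that add atoms: none
Why: Conjugate reduction of the enone by the phosphine-stabilised copper hydride, which should leave the isolated vinyl groups, the ester and the alkyl chloride alone; C10 keeps its thermodynamically preferred equatorial substituent.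

Step 15
Reactants: 23 diene ester
Product: 24 (3Z)-nine-membered lactone (ring C1–C2–C3=C4–C5–O–C8(=O)–C9–C10, fused to the cyclohexanone at C1/C10; C5 carries CH2OPMB and the CHCl–CH2OSiEt3 arm; 2,9,14-tris-OTBS)
Conditions: second-generation Hoveyda–Grubbs catalyst RuCl2(H2IMes)(=CH-C6H4-2-Oi-Pr) (10 mol %), toluene (1 mM), 80 °C
Reagents that add atoms: none
Why: Ring-closing metathesis of two monosubstituted vinyl groups; the nine-membered ring can only hold the Z alkene, and the quaternary centres C1 and C5 should favour the folded conformer.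

Step 16
Reactants: 24 keto lactone
Product: 25 bis-methylenated compound (C11=C20 exocyclic alkene and C8=C17H2 exocyclic enol ether of the nine-membered cyclic ether)
Conditions: Cp2TiMe2 (5 equiv), toluene, 70 °C, dark; filtration through basic alumina
Reagents that add atoms: dimethyltitanocene, C[Ti](C)(C1C=CC=C1)C1C=CC=C1
Why: Carbonyl methylenation by Cp2Ti=CH2 generated thermally from Cp2TiMe2, which converts ketones and esters or lactones alike and is non-basic, so C9 and C10 are not epimerised.

Step 17
Reactants: 25 enol ether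
Product: 26 primary alcohol (C19H2OH on C6; triethylsilyl group removed)
Conditions: HF·pyridine, pyridine, THF, 0 °C
Reagents that add atoms: none
Why: Fluoride-mediated desilylation; the primary triethylsilyl ether cleaves much faster than the three hindered secondary TBS ethers, and the pyridine buffer should protect the acid-labile enol ether.

Step 18
Reactants: 26 primary alcohol
Product: 27 α-chloro carboxylic acid (C19 acid on C6; handled as its N-methylmorpholinium salt)
Conditions: (n-Pr4N)RuO4 (10 mol %), N-methylmorpholine N-oxide monohydrate (10 equiv), MeCN, rt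
Reagents that add atoms: N-methylmorpholine N-oxide monohydrate, C[N+]1([O-])CCOCC1.O
Why: Perruthenate-catalysed oxidation of the primary alcohol through the aldehyde hydrate to the acid under non-acidic conditions, chosen so that the enol ether never meets a free strong acid.

Step 19
Reactants: 27 carboxylic acid (salt)
Product: 29 diazo ketone (C6–C19(=O)–C7H=N2), via mixed anhydride 28 (not isolated)
Conditions: i-BuOCOCl, N-methylmorpholine, THF, −20 °C; then CH2N2, Et2O, 0 °C
Reagents that add atoms: diazomethane, C=[N+]=[N-]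
Why: Mixed-anhydride acylation of diazomethane as in step 3, a base-buffered route to the diazo ketone that avoids HCl; the diazomethane carbon becomes C7.

Step 20
Reactants: 29 diazo ketone
Product: 31 cyclobutanone (C5–O–C8–C7–C6 tetrahydrofuran cis-fused at C7–C8 to the C8–C17–C19(=O)–C7 cyclobutanone, bridging the new ten-membered carbocycle), via ketene 30 (not isolated)
Conditions: hν (365 nm LED), degassed benzene (2 mM), rt, then 45 °C
Reagents that add atoms: none
Why: Photochemical Wolff rearrangement (C6 migrates with retention from C19 to C7, loss of N2) gives the aldoketene C6–C7H=C19=O, which adds thermally across the electron-rich exocyclic enol ether C8=C17 in a [2+2] cycloaddition, C19 bonding to C17 and C7 to C8. The closest known reaction types are the intramolecular ketene–alkene cycloaddition to bicyclo[3.2.0]heptan-6-ones and the intermolecular ketene–enol ether cycloaddition to 3-alkoxycyclobutanones. Three rings close: the cyclobutanone by the cycloaddition itself, the tetrahydrofuran in a 5-exo sense with respect to C8=C17 through the three-atom tether C6–C5–O, and the C1–C10 carbocycle by the same C7–C8 bond, which bridges the nine-membered ether to an 11-oxabicyclo[6.2.1]undecene. C8 is controlled by C5, because the ketene arm can reach only the enol ether face on its own side of the ring, which forces C4 and C9 cis on the tetrahydrofuran; C7 is controlled by the obligatory cis fusion of the bicyclo[3.2.0] unit. The step needs regioselectivity, secured by the match of the electrophilic ketene carbonyl carbon with the nucleophilic CH2 terminus and by the tether length, and chemoselectivity over the C3=C4 and C11=C20 alkenes, secured by the far higher nucleophilicity and proximity of the enol ether. Direct irradiation rather than metal catalysis is chosen to favour the concerted Wolff pathway over free-carbene reactions.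

Step 21
Reactants: 31 cyclobutanone
Product: 32 γ-lactone (7,8-lactone with C17H2; O inserted between C19 and C7)
Conditions: 30% H2O2, AcOH, 0 °C
Reagents that add atoms: hydrogen peroxide, OO
Why: Baeyer–Villiger oxidation of the strained cyclobutanone; the secondary ring-fusion carbon C7 should migrate in preference to the primary C17 and with retention, and the mild peroxide conditions should spare both alkenes; this removes the temporary C7–C19 bond.

Step 22
Reactants: 32 γ-lactone
Product: 34 17-methyl lactone (2,9,14-tris-OTBS, 16-OPMB), via lithium enolate 33 (not isolated)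
Conditions: LiN(SiMe3)2, THF, −78 °C; MeI, −78 → −45 °C
Reagents that add atoms: iodomethane, CI
Why: Alkylation of the lithium lactone enolate; iodomethane should approach C17 anti to the bulky C9 branch on the adjacent quaternary C8, that is on the face of the ether oxygen, which is also the expected thermodynamic epimer, and the low temperature should suppress β-elimination of the C8 oxygen.

Step 23
Reactants: 34 tris-silyl ether
Product: 35 2,9,14-triol (16-OPMB)
Conditions: HF·pyridine, THF, 0 °C → rt
Reagents that add atoms: none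
Why: Fluoride cleavage of the three secondary TBS ethers under weakly acidic conditions tolerated by lactone, chloride, PMB ether and alkenes.

Step 24
Reactants: 35 triol
Product: 36 2,9,14-triacetate (16-OPMB)
Conditions: Ac2O, DMAP, pyridine, rt
Reagents that add atoms: acetic anhydride, CC(=O)OC(C)=O
Why: DMAP-catalysed acetylation of the three secondary alcohols while C16–O is still protected.

Step 25
Reactants: 36 triacetate PMB ether
Product: 37 CNP0408507.1 (target)
Conditions: DDQ, CH2Cl2/pH 7 buffer, 0 °C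
Reagents that add atoms: none
Why: Oxidative cleavage of the 4-methoxybenzyl ether by DDQ, orthogonal to acetates, lactone, chloride and the two alkenes, frees the C16 primary alcohol.

**Compound list**

1 | D-serine | N[C@H](CO)C(=O)O | starting material
2 | (R)-2-chloro-3-hydroxypropanoic acid | OC(=O)[C@H](Cl)CO | intermediate
3 | triethylsilyl (R)-2-chloro-3-(triethylsilyloxy)propanoate (not isolated) | CC[Si](CC)(CC)OC(=O)[C@H](Cl)CO[Si](CC)(CC)CC | intermediate
4 | (R)-2-chloro-3-(triethylsilyloxy)propanoic acid | OC(=O)[C@H](Cl)CO[Si](CC)(CC)CC | intermediate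
5 | isobutyl carbonic mixed anhydride of 4 (not isolated) | CC(C)COC(=O)OC(=O)[C@H](Cl)CO[Si](CC)(CC)CC | intermediate
6 | (R)-3-chloro-1-diazo-4-(triethylsilyloxy)butan-2-one | [N-]=[N+]=CC(=O)[C@H](Cl)CO[Si](CC)(CC)CC | intermediate
7 | (R)-3-chloro-1-(4-methoxybenzyloxy)-4-(triethylsilyloxy)butan-2-one | COc1ccc(COCC(=O)[C@H](Cl)CO[Si](CC)(CC)CC)cc1 | intermediate
8 | (3R,4R)-4-chloro-3-[(4-methoxybenzyloxy)methyl]-5-(triethylsilyloxy)pent-1-en-3-ol | O[C@](C=C)(COCc1ccc(OC)cc1)[C@H](Cl)CO[Si](CC)(CC)CC | intermediate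
9 | bromoacetate of 8 | BrCC(=O)O[C@](C=C)(COCc1ccc(OC)cc1)[C@H](Cl)CO[Si](CC)(CC)CC | intermediate
10 | (nitrooxy)acetate of 8 (not isolated) | [O-][N+](=O)OCC(=O)O[C@](C=C)(COCc1ccc(OC)cc1)[C@H](Cl)CO[Si](CC)(CC)CC | intermediate
11 | glyoxylate (2-oxoacetate) of 8 | O=CC(=O)O[C@](C=C)(COCc1ccc(OC)cc1)[C@H](Cl)CO[Si](CC)(CC)CC | intermediate
12 | methacrolein (2-methylprop-2-enal) | CC(=C)C=O | starting material
13 | (E)-1-(trimethylsilyloxy)buta-1,3-diene | C=C/C=C/O[Si](C)(C)C | starting material
14 | (1R,2S)-1-methyl-2-(trimethylsilyloxy)cyclohex-3-ene-1-carbaldehyde (not isolated) | C1C=C[C@H](O[Si](C)(C)C)[C@](C)(C=O)C1 | intermediate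
15 | (1R,2S)-2-hydroxy-1-methylcyclohex-3-ene-1-carbaldehyde | C1C=C[C@H](O)[C@](C)(C=O)C1 | intermediate
16 | (S)-1-[(1S,2S)-2-hydroxy-1-methylcyclohex-3-en-1-yl]prop-2-en-1-ol | C1C=C[C@H](O)[C@](C)([C@@H](O)C=C)C1 | intermediate
17 | bis(tert-butyldimethylsilyl) ether of 16 | C1C=C[C@H](O[Si](C)(C)C(C)(C)C)[C@](C)([C@@H](O[Si](C)(C)C(C)(C)C)C=C)C1 | intermediate
18 | (4S,5S)-4-(tert-butyldimethylsilyloxy)-5-[(1S)-1-(tert-butyldimethylsilyloxy)prop-2-en-1-yl]-5-methylcyclohex-2-en-1-one | O=C1C=C[C@H](O[Si](C)(C)C(C)(C)C)[C@](C)([C@@H](O[Si](C)(C)C(C)(C)C)C=C)C1 | intermediate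
19 | lithium cross-conjugated dienolate of 18 (C10=C11–OLi; not isolated) | [Li]OC=1C=C[C@H](O[Si](C)(C)C(C)(C)C)[C@](C)([C@@H](O[Si](C)(C)C(C)(C)C)C=C)C=1 | intermediate
20 | triisopropoxytitanium dienolate of 18 (not isolated) | CC(C)O[Ti](OC(C)C)(OC(C)C)OC=1C=C[C@H](O[Si](C)(C)C(C)(C)C)[C@](C)([C@@H](O[Si](C)(C)C(C)(C)C)C=C)C=1 | intermediate
21 | syn-aldol adduct: α-hydroxy ester linking C10 of 18 to the glyoxylate carbon (C9), ester of 8, free 9-OH | O=C1C=C[C@H](O[Si](C)(C)C(C)(C)C)[C@](C)([C@@H](O[Si](C)(C)C(C)(C)C)C=C)[C@H]1[C@H](O)C(=O)O[C@](C=C)(COCc2ccc(OC)cc2)[C@H](Cl)CO[Si](CC)(CC)CC | intermediate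
22 | 9-O-TBS ether of 21 | O=C1C=C[C@H](O[Si](C)(C)C(C)(C)C)[C@](C)([C@@H](O[Si](C)(C)C(C)(C)C)C=C)[C@H]1[C@H](O[Si](C)(C)C(C)(C)C)C(=O)O[C@](C=C)(COCc2ccc(OC)cc2)[C@H](Cl)CO[Si](CC)(CC)CC | intermediate
23 | C12–C13 dihydro-22 (saturated C11 ketone, diene ester) | O=C1CC[C@H](O[Si](C)(C)C(C)(C)C)[C@](C)([C@@H](O[Si](C)(C)C(C)(C)C)C=C)[C@H]1[C@H](O[Si](C)(C)C(C)(C)C)C(=O)O[C@](C=C)(COCc2ccc(OC)cc2)[C@H](Cl)CO[Si](CC)(CC)CC | intermediate
24 | (3Z)-nine-membered lactone fused to the C11 cyclohexanone; C5 bears CH2OPMB and CHCl–CH2OSiEt3; 2,9,14-tris-OTBS | O=C1CC[C@H](O[Si](C)(C)C(C)(C)C)[C@]2(C)[C@@H](O[Si](C)(C)C(C)(C)C)/C=C\[C@]([C@H](Cl)CO[Si](CC)(CC)CC)(COCc3ccc(OC)cc3)OC(=O)[C@@H](O[Si](C)(C)C(C)(C)C)[C@@H]12 | intermediate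
25 | 11(20)-methylene, C8=C17H2 exocyclic enol ether of the nine-membered cyclic ether | C=C1CC[C@H](O[Si](C)(C)C(C)(C)C)[C@]2(C)[C@@H](O[Si](C)(C)C(C)(C)C)/C=C\[C@]([C@H](Cl)CO[Si](CC)(CC)CC)(COCc3ccc(OC)cc3)OC(=C)[C@@H](O[Si](C)(C)C(C)(C)C)[C@@H]12 | intermediate
26 | primary alcohol (25 without the triethylsilyl group) | C=C1CC[C@H](O[Si](C)(C)C(C)(C)C)[C@]2(C)[C@@H](O[Si](C)(C)C(C)(C)C)/C=C\[C@]([C@H](Cl)CO)(COCc3ccc(OC)cc3)OC(=C)[C@@H](O[Si](C)(C)C(C)(C)C)[C@@H]12 | intermediate
27 | α-chloro carboxylic acid (C19 acid on C6), handled as N-methylmorpholinium salt | C=C1CC[C@H](O[Si](C)(C)C(C)(C)C)[C@]2(C)[C@@H](O[Si](C)(C)C(C)(C)C)/C=C\[C@]([C@H](Cl)C(=O)O)(COCc3ccc(OC)cc3)OC(=C)[C@@H](O[Si](C)(C)C(C)(C)C)[C@@H]12 | intermediate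
28 | isobutyl carbonic mixed anhydride of 27 (not isolated) | C=C1CC[C@H](O[Si](C)(C)C(C)(C)C)[C@]2(C)[C@@H](O[Si](C)(C)C(C)(C)C)/C=C\[C@]([C@H](Cl)C(=O)OC(=O)OCC(C)C)(COCc3ccc(OC)cc3)OC(=C)[C@@H](O[Si](C)(C)C(C)(C)C)[C@@H]12 | intermediate
29 | diazo ketone (C6–C19(=O)–C7H=N2) | C=C1CC[C@H](O[Si](C)(C)C(C)(C)C)[C@]2(C)[C@@H](O[Si](C)(C)C(C)(C)C)/C=C\[C@]([C@H](Cl)C(=O)C=[N+]=[N-])(COCc3ccc(OC)cc3)OC(=C)[C@@H](O[Si](C)(C)C(C)(C)C)[C@@H]12 | intermediate
30 | aldoketene (C6–C7H=C19=O; not isolated) | C=C1CC[C@H](O[Si](C)(C)C(C)(C)C)[C@]2(C)[C@@H](O[Si](C)(C)C(C)(C)C)/C=C\[C@]([C@H](Cl)C=C=O)(COCc3ccc(OC)cc3)OC(=C)[C@@H](O[Si](C)(C)C(C)(C)C)[C@@H]12 | intermediate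
31 | cyclobutanone (5,8-epoxy bridge, C7–C8 and C17–C19 bonds formed, temporary C7–C19 bond) | C=C1CC[C@H](O[Si](C)(C)C(C)(C)C)[C@]2(C)[C@@H](O[Si](C)(C)C(C)(C)C)/C=C\[C@]3(COCc5ccc(OC)cc5)O[C@]4(CC(=O)[C@H]4[C@H]3Cl)[C@@H](O[Si](C)(C)C(C)(C)C)[C@@H]12 | intermediate
32 | 7,8-γ-lactone with C17H2 | C=C1CC[C@H](O[Si](C)(C)C(C)(C)C)[C@]2(C)[C@@H](O[Si](C)(C)C(C)(C)C)/C=C\[C@]3(COCc5ccc(OC)cc5)O[C@]4(CC(=O)O[C@H]4[C@H]3Cl)[C@@H](O[Si](C)(C)C(C)(C)C)[C@@H]12 | intermediate
33 | lithium enolate of 32 (not isolated) | C=C1CC[C@H](O[Si](C)(C)C(C)(C)C)[C@]2(C)[C@@H](O[Si](C)(C)C(C)(C)C)/C=C\[C@]3(COCc5ccc(OC)cc5)O[C@]4(C=C(O[Li])O[C@H]4[C@H]3Cl)[C@@H](O[Si](C)(C)C(C)(C)C)[C@@H]12 | intermediate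
34 | 17-methyl lactone, 2,9,14-tris-OTBS, 16-OPMB | C=C1CC[C@H](O[Si](C)(C)C(C)(C)C)[C@]2(C)[C@@H](O[Si](C)(C)C(C)(C)C)/C=C\[C@]3(COCc5ccc(OC)cc5)O[C@]4([C@@H](C)C(=O)O[C@H]4[C@H]3Cl)[C@@H](O[Si](C)(C)C(C)(C)C)[C@@H]12 | intermediate
35 | 2,9,14-triol, 16-OPMB | C=C1CC[C@H](O)[C@]2(C)[C@@H](O)/C=C\[C@]3(COCc5ccc(OC)cc5)O[C@]4([C@@H](C)C(=O)O[C@H]4[C@H]3Cl)[C@@H](O)[C@@H]12 | intermediate
36 | 2,9,14-triacetate, 16-OPMB | C=C1CC[C@H](OC(C)=O)[C@]2(C)[C@@H](OC(C)=O)/C=C\[C@]3(COCc5ccc(OC)cc5)O[C@]4([C@@H](C)C(=O)O[C@H]4[C@H]3Cl)[C@@H](OC(C)=O)[C@@H]12 | intermediate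
37 | CNP0408507.1 | C=C1CC[C@H](OC(C)=O)[C@]2(C)[C@@H](OC(C)=O)/C=C\[C@]3(CO)O[C@]4([C@@H](C)C(=O)O[C@H]4[C@H]3Cl)[C@@H](OC(C)=O)[C@@H]12 | target

**Step count and risks**

Total step count: 25. Longest linear sequence: 21 steps (steps 1–7, then 12–25); fragment 2 takes steps 8–11.

The three steps most likely to fail:

Step 15 (ring-closing metathesis). The two hindered vinyl groups (one on quaternary C5, one neopentylic at C2) may not be brought together because the tertiary ester prefers its extended s-trans form, so catalyst decay or oligomerisation could outrun closure of the nine-membered lactone.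

Step 20 (Wolff rearrangement and [2+2] cycloaddition). Under irradiation the excited diazo ketone may be diverted to carbene chemistry at the neighbouring C5 ether oxygen (oxonium ylide formation), or the ketene may be lost by secondary photoreactions before it meets the enol ether. The fallback separates homologation from cycloaddition and generates the same ketene thermally, setting out from 29 and returning at 31. Silver benzoate AgO2CPh (cat.) and Et3N in THF/H2O (Arndt–Eistert homologation) give the homologous acid F1 (C6–C7H2–C19O2H, kept as its triethylammonium salt). 1-Chloro-N,N,2-trimethylpropenylamine converts it under neutral conditions into the acid chloride F2. Slow addition of F2 to i-Pr2NEt in toluene at 80 °C under high dilution dehydrochlorinates it to ketene 30, which cyclises to 31 in the dark.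

Step 22 (C17 methylation). The facial selectivity of the alkylation may be poor or reversed, since the concave face is also flanked by the C16 arm. The fallback sets C17 by protonation instead of C–C bond formation, which inverts the outcome of a given facial preference; it sets out from 32 and returns at 34. The enolate 33 is trapped with dimethylmethyleneammonium iodide to give the Mannich base F3. Quaternisation with MeI gives the ammonium salt F4, and elimination with DBU gives the α-methylene lactone F5. Conjugate reduction of F5 with [(Ph3P)CuH]6, followed by kinetic protonation of the resulting enolate with t-BuOH from its more exposed face, then gives 34.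

**Further compounds**

F1 | step 20 | homologous acid (C6–C7H2–C19O2H) | C=C1CC[C@H](O[Si](C)(C)C(C)(C)C)[C@]2(C)[C@@H](O[Si](C)(C)C(C)(C)C)/C=C\[C@]([C@H](Cl)CC(=O)O)(COCc3ccc(OC)cc3)OC(=C)[C@@H](O[Si](C)(C)C(C)(C)C)[C@@H]12
F2 | step 20 | acid chloride of F1 | C=C1CC[C@H](O[Si](C)(C)C(C)(C)C)[C@]2(C)[C@@H](O[Si](C)(C)C(C)(C)C)/C=C\[C@]([C@H](Cl)CC(=O)Cl)(COCc3ccc(OC)cc3)OC(=C)[C@@H](O[Si](C)(C)C(C)(C)C)[C@@H]12
F3 | step 22 | 17-(dimethylaminomethyl) lactone (Mannich base) | C=C1CC[C@H](O[Si](C)(C)C(C)(C)C)[C@]2(C)[C@@H](O[Si](C)(C)C(C)(C)C)/C=C\[C@]3(COCc5ccc(OC)cc5)O[C@]4(C(CN(C)C)C(=O)O[C@H]4[C@H]3Cl)[C@@H](O[Si](C)(C)C(C)(C)C)[C@@H]12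
F4 | step 22 | trimethylammonium iodide of F3 | C=C1CC[C@H](O[Si](C)(C)C(C)(C)C)[C@]2(C)[C@@H](O[Si](C)(C)C(C)(C)C)/C=C\[C@]3(COCc5ccc(OC)cc5)O[C@]4(C(C[N+](C)(C)C)C(=O)O[C@H]4[C@H]3Cl)[C@@H](O[Si](C)(C)C(C)(C)C)[C@@H]12.[I-]
F5 | step 22 | 17-methylene lactone | C=C1CC[C@H](O[Si](C)(C)C(C)(C)C)[C@]2(C)[C@@H](O[Si](C)(C)C(C)(C)C)/C=C\[C@]3(COCc5ccc(OC)cc5)O[C@]4(C(=C)C(=O)O[C@H]4[C@H]3Cl)[C@@H](O[Si](C)(C)C(C)(C)C)[C@@H]12
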